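## Analysis of the target

The target is a 2,3-dimethylchroman-4-one. Chromanone locants are used throughout (O1, C2, C3, C4, C4a, C5–C8, C8a), and the chain on C8 is C1′ (benzylic CH), C2′ (CH2) and C3′ (carboxyl). Ring A is fully substituted: C5–OH (hydrogen-bonded to C4=O), C6 prenyl, C7–OCH3, C8 carrying CH(Ph)CH2CO2H, C8a–O1 and C4a–C4. There are three stereocentres: C2 (S) and C3 (R) with the two methyl groups cis, and C1′ (R). C1′ is four bonds from C2 and cannot relay to it, so ring B and the side chain must be controlled separately, and any ring B closure gives diastereomers, not enantiomers. The cis arrangement is the less stable one: C3 epimerises through the enol or enolate, and the enolate can also expel the C8a phenoxide (retro-oxa-Michael), which would scramble C2. The prenyl group cyclises onto a neighbouring free phenol in strong acid. The C3′ carboxyl, as acid or ester, closes to a six-membered aryl lactone whenever the phenol at C8a or C7 is free. The difficulty is therefore the regiochemistry of six different ring substituents, a kinetic cis relationship and a remote stereocentre. The route rests on two features. C4 is a lone carbonyl carbon between C4a and the four-carbon unit C3(CH3)–C2(CH3), so ring B is an ortho-iodophenol (C4a–I, C8a–OH), carbon monoxide and buta-1,2-diene. The C8 chain with O1 beside it is a 4-phenyl-3,4-dihydrocoumarin whose lactone oxygen is O1.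

## Retrosynthetic reasoning

**19 to 18.** The O5–H bond is unmasked last; no skeletal bond is cut. O5 and O8a are both ortho to C4a, so a free O5–H would compete in the ring closure. The acetal in 18 is peri to C4=O and is the easiest one to hydrolyse, so mild aqueous acid should be enough.

**18 to 17 to 16.** The C3′ carboxyl is taken back to a primary alcohol and then to its silyl ether. An ester at C3′ beside the free O8a–H that the ring closure needs would lactonise under warm, basic conditions and remove the nucleophile. A bulkier ester would only slow this and would need strong acid for removal. A silyl ether is inert, and the price is one desilylation and one neutral oxidation after C3 is set.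

**16 to 15.** The C3–H bond is cut, so the C3 methyl becomes an exocyclic methylene. This keeps the epimerisable centre out of the ring-forming step and lets C3 be set last, by kinetic protonation relative to C2.

**15 to 12, 13 and 14.** C4a–C4, C4–C3 and O1–C2 are cut together. This removes ring B completely and leaves carbon monoxide 13, buta-1,2-diene 14 and aryl iodide 12. A cut at C4a–C4 alone would demand acylation of a crowded, electron-rich arene with an enolisable acyl donor. The forward reaction must insert 13 before 14, close on the methyl-bearing allyl terminus and set C2.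

**12 to 11 to 10 to 9.** The C4a–I bond is removed first; C4a is the only ring carbon with hydrogen and is ortho to the free phenol. The silyl group is taken off, and then O8a–H and C3′–OH are joined as the lactone of 9. The lactone therefore protects O8a through all earlier steps, and its reduction releases exactly the phenol needed, with C3′ already at the alcohol level.

**9 to 7 and 8.** The C1′–phenyl bond is cut as a conjugate arylation. The opposite polarity would need an ortho,ortho′-dioxygenated arylmetal, which is hindered and protodemetalates. Coumarin 7 is a flat enoate, and catalyst control of its two faces is established for the parent ring system.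

**7 to 5 (through 6).** The C6–prenyl bond is cut as a [3,3] shift from the oxygen that becomes O7. Its other ortho carbon is the ring-fusion carbon, so only C6 can accept the allyl unit. The O7–CH3 bond is then formed on phenol 6.

**5 to 2 and 4; 2 to 1; 4 to 3.** The tertiary allyl–oxygen bond is cut to phenol 2 and carbonate 4, which comes from alcohol 3. Phenol 2 comes from 1 by acetal formation at the more acidic hydroxyl, the one that becomes O5.

## Alternatives that were turned down

**Alternative 1:** Ring A is cut at C7–C8, C4a–C8a and C6–C7 into 3-ethoxycyclobutenone A2 and siloxyalkyne A3, which already carries C1′.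
- **Forward step:** heating should give phenol A1 by opening of A2 to a vinylketene, [2+2] addition to A3, four-electron opening and six-electron closure.
- **For:** it is convergent and regiodefined. On one point it is stronger than the chosen route: the three ring oxygens emerge differentiated (C5–OEt, C7–OH, C8a–OSi) in one step, where the chosen route needs steps 1, 3 and 4.
- **Against:** C4a and C6 are left as C–H and nothing of ring B is built, so prenylation, C-acylation of a crowded arene and both ring B centres remain. A3 needs the benzylic centre set on an acyclic alkyne and a sensitive ynol ether. O5 arrives as an ethyl ether whose late cleavage must spare O7–CH3 and the prenyl group. A1 has free O7–H beside the C3′ ester and would lactonise at the annulation temperature.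
- **Comparison:** roughly five steps to A3 and at least nine after A1. The chosen route buys ring A as 1 and spends its invention where three bonds and a stereocentre form at once.

**Alternative 2:** Ring B is cut at C2–C3. The precursor is diazoketone A5, with a 2-diazopropanoyl group on C4a and an ethyl group on O8a.
- **Forward step:** Rh2(S-PTTL)4, a divalent rhodium dimer, should form the carbenoid at C3, which inserts into a methylene C–H bond of the ethoxy group to give A4.
- **For:** C2, C3 and their cis relation are set in one catalytic step, which is stronger than the chosen route (steps 9 and 10 are needed there). O8a is never a free phenol, so lactonisation cannot occur. Asymmetric insertion next to an ether oxygen has precedent on simple aryl ethers, which the asymmetric form of step 9 lacks.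
- **Against:** a methyl-bearing carbenoid undergoes 1,2-hydride shift to the aryl vinyl ketone. The ethoxy oxygen can form an oxonium ylide that rearranges to a benzofuranone. The prenyl alkene can be cyclopropanated, and the catalyst must override C1′. A5 needs C-acylation at C4a and a diazo transfer to an unactivated ketone (three to four steps). The end game needs acetate and ester cleavage by base next to the epimerisable C3.
- **Comparison:** the chosen route takes C4 from CO, needs no acylation, and ends under neutral or mildly acidic conditions.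

**Alternative 3:** Ring B is cut at O1–C2. The precursor A7 is an ortho-hydroxyaryl ketone whose anti-(2R,3R)-3-hydroxy-2-methylbutanoyl chain derives from the chiral-pool ester A8.
- **Forward step:** Mitsunobu activation (PPh3, diisopropyl azodicarboxylate) of the secondary alcohol and displacement by O8a with inversion should give the cis product A6.
- **For:** every step is known, and both ring B centres come from the chiral pool with secure absolute configuration. This is stronger than the chosen route on reliability of stereocontrol. The closure is neutral and at room temperature.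
- **Against:** the activated β-hydroxy ketone can eliminate to the tigloyl ketone, whose oxa-Michael closure favours trans. The α-centre of the acyl donor can epimerise during C-acylation at C4a. A7 also has free O8a–H beside an ester. The sequence is linear and about four steps longer.
- **Comparison:** the chosen route is shorter and convergent and builds ring B from two gases. This alternative is kept, adapted, as the fallback for step 9.

Key step: step 9

Assumption: (R)-SEGPHOS in step 5 and the (S,S)-bisoxazoline in step 9 are taken to give the configurations shown by analogy with their simplest substrates; if the sense is opposite, the ligand antipode is used with no other change.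

## Route

Step 1
Reactants: 1 5,7-dihydroxycoumarin
Product: 2 5-hydroxy-7-(methoxymethoxy)-2H-chromen-2-one
Conditions: K2CO3 (1.1 equiv), MOMCl (1.05 equiv), acetone, 0 °C → rt
Reagents that add atoms: chloromethyl methyl ether, COCCl
Why: Williamson-type O-alkylation; with one equivalent of base the more acidic, unhindered 7-OH (para to C4a of the enoate) should be ionised and alkylated first, leaving the peri 5-OH free; bis-ether and recovered 1 are separable at this first step.

Step 2
Reactants: 3 2-methylbut-3-en-2-ol
Product: 4 methyl 2-methylbut-3-en-2-yl carbonate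
Conditions: n-BuLi, THF, −78 °C; ClCO2Me, −78 → 0 °C
Reagents that add atoms: methyl chloroformate, COC(=O)Cl
Why: acylation of the lithium alkoxide of a tertiary allylic alcohol, the standard way to allylic carbonates for Tsuji–Trost chemistry.

Step 3
Reactants: 2 5-hydroxy-7-(methoxymethoxy)-2H-chromen-2-one; 4 methyl 2-methylbut-3-en-2-yl carbonate
Product: 5 7-(methoxymethoxy)-5-[(2-methylbut-3-en-2-yl)oxy]-2H-chromen-2-one
Conditions: Pd(PPh3)4 (3 mol%), THF, 0 °C → rt
Reagents that add atoms: none
Why: Tsuji–Trost O-allylation; ionisation of 4 gives the 1,1-dimethylallyl palladium cation, CO2 and methoxide, which deprotonates the phenol, and the phenoxide should attack the more substituted terminus under kinetic control to give the tertiary aryl ether; the reaction is stopped before re-ionisation can equilibrate it to the linear ether.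

Step 4
Reactants: 5 7-(methoxymethoxy)-5-[(2-methylbut-3-en-2-yl)oxy]-2H-chromen-2-one
Product: 7 5-methoxy-7-(methoxymethoxy)-6-(3-methylbut-2-en-1-yl)-2H-chromen-2-one, via 5-hydroxy-7-(methoxymethoxy)-6-prenylcoumarin 6 (not isolated)
Conditions: DMF, 120 °C; then K2CO3, MeI, rt
Reagents that add atoms: iodomethane, CI
Why: aromatic Claisen rearrangement ([3,3]) to the only ortho carbon bearing hydrogen (the other is the ring-fusion carbon), which inverts the allyl unit to a prenyl group; phenol 6 is then methylated in the same flask (Williamson), and the coumarin lactone is inert to carbonate in DMF.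

Step 5
Reactants: 7 5-methoxy-7-(methoxymethoxy)-6-(3-methylbut-2-en-1-yl)-2H-chromen-2-one; 8 phenylboronic acid
Product: 9 (4R)-5-methoxy-7-(methoxymethoxy)-6-(3-methylbut-2-en-1-yl)-4-phenyl-3,4-dihydro-2H-chromen-2-one
Conditions: Rh(acac)(C2H4)2 (3 mol%), (R)-SEGPHOS (3.3 mol%), PhB(OH)2 (5 equiv), dioxane–H2O (10:1), 60 °C
Reagents that add atoms: none
Why: Hayashi–Miyaura asymmetric 1,4-addition; phenyl–rhodium adds across C3=C4 of the coumarin and water protonates the rhodium enolate; the chiral bisphosphine selects the enoate face and sets the benzylic centre (C1′ of the target) as R; the prenyl alkene and acetal are inert.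

Step 6
Reactants: 9 (4R)-5-methoxy-7-(methoxymethoxy)-6-(3-methylbut-2-en-1-yl)-4-phenyl-3,4-dihydro-2H-chromen-2-one
Product: 10 2-[(1R)-3-hydroxy-1-phenylpropyl]-3-methoxy-5-(methoxymethoxy)-4-(3-methylbut-2-en-1-yl)phenol
Conditions: LiBH4, THF, 0 °C → rt
Reagents that add atoms: none
Why: hydride reduction of the aryl ester (lactone) to the primary alcohol and the phenol that becomes O8a–H; the benzylic centre is β to the carbonyl, not enolisable, and stays R.

Step 7
Reactants: 10 2-[(1R)-3-hydroxy-1-phenylpropyl]-3-methoxy-5-(methoxymethoxy)-4-(3-methylbut-2-en-1-yl)phenol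
Product: 11 2-[(1R)-3-{[tert-butyl(dimethyl)silyl]oxy}-1-phenylpropyl]-3-methoxy-5-(methoxymethoxy)-4-(3-methylbut-2-en-1-yl)phenol
Conditions: TBSCl (1.1 equiv), imidazole, CH2Cl2, 0 °C
Reagents that add atoms: tert-butyldimethylsilyl chloride, CC(C)(C)[Si](C)(C)Cl
Why: silylation of the primary alcohol should be faster than that of the neutral phenol with a branched ortho substituent; any aryl silyl ether formed would be returned to the phenol by a brief K2CO3–MeOH wash.

Step 8
Reactants: 11 2-[(1R)-3-{[tert-butyl(dimethyl)silyl]oxy}-1-phenylpropyl]-3-methoxy-5-(methoxymethoxy)-4-(3-methylbut-2-en-1-yl)phenol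
Product: 12 2-[(1R)-3-{[tert-butyl(dimethyl)silyl]oxy}-1-phenylpropyl]-6-iodo-3-methoxy-5-(methoxymethoxy)-4-(3-methylbut-2-en-1-yl)phenol
Conditions: NIS (1.05 equiv), CH2Cl2, −20 → 0 °C, dark
Reagents that add atoms: N-iodosuccinimide, O=C1CCC(=O)N1I
Why: electrophilic aromatic iodination at the only unsubstituted ring carbon, ortho to the free phenol and to O5 and para to O7; the phenol ring should react faster than the prenyl alkene, which has no neighbouring free hydroxyl to trap an iodonium ion.

Step 9
Reactants: 12 2-[(1R)-3-{[tert-butyl(dimethyl)silyl]oxy}-1-phenylpropyl]-6-iodo-3-methoxy-5-(methoxymethoxy)-4-(3-methylbut-2-en-1-yl)phenol; 13 carbon monoxide; 14 buta-1,2-diene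
Product: 15 (2S)-8-[(1R)-3-{[tert-butyl(dimethyl)silyl]oxy}-1-phenylpropyl]-7-methoxy-5-(methoxymethoxy)-2-methyl-3-methylidene-6-(3-methylbut-2-en-1-yl)-2,3-dihydro-4H-chromen-4-one
Conditions: Pd(OAc)2 (5 mol%), (S,S)-2,2′-isopropylidenebis(4-phenyl-2-oxazoline) (10 mol%), i-Pr2NEt (2 equiv), CO (5 atm), buta-1,2-diene (5 equiv), toluene, 70 °C, pressure vessel
Reagents that add atoms: none
Why: Proposed new method: zerovalent palladium, formed from Pd(OAc)2 and the bisoxazoline under CO, adds oxidatively to the C4a–I bond of 12, CO inserts to the aroyl complex, the aroyl group is transferred to the central carbon of 14, and the C8a phenoxide attacks the CH(CH3) terminus of the resulting π-allyl complex anti to palladium, which forms C4a–C4, C4–C3 and O1–C2 and returns zerovalent palladium. The closest known reaction types are the non-asymmetric palladium-catalysed carbonylative annulation of o-iodophenols with allenes to 3-methylenechroman-4-ones and the bisoxazoline-controlled annulation of allenes with o-iodophenols and o-iodoanilides without CO; joining the two is what is new. Ring B closes by C–O bond formation in a 6-exo attack on the allyl terminus, the C–Pd bond that breaks lying outside the new ring. C2 is the only new stereocentre: the two diastereomeric π-allyl complexes interconvert by η3–η1–η3 slippage through the CH2 terminus and the C2-symmetric ligand decides which is attacked, so control is by the catalyst, and the remote C1′ centre only makes the minor C2 epimer a separable diastereomer. CO insertion before allene insertion is secured by the two ortho oxygen substituents flanking the aryl–palladium bond, which slow coordination of the allene but not of CO. Attack at the substituted terminus, the regiochemistry of both precedents with monosubstituted allenes, gives the exocyclic methylene and not the 3-ethylidene isomer. O8a is the only nucleophile because O5 is an acetal and the C3′ oxygen a silyl ether, and migration of the double bond into the ring (to the 2,3-dimethylchromone) is held back by the moderate temperature and immediate use of 15.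

Step 10
Reactants: 15 (2S)-8-[(1R)-3-{[tert-butyl(dimethyl)silyl]oxy}-1-phenylpropyl]-7-methoxy-5-(methoxymethoxy)-2-methyl-3-methylidene-6-(3-methylbut-2-en-1-yl)-2,3-dihydro-4H-chromen-4-one
Product: 16 (2S,3R)-8-[(1R)-3-{[tert-butyl(dimethyl)silyl]oxy}-1-phenylpropyl]-7-methoxy-5-(methoxymethoxy)-2,3-dimethyl-6-(3-methylbut-2-en-1-yl)-2,3-dihydro-4H-chromen-4-one
Conditions: [CuH(PPh3)]6 (0.5 equiv), THF, −20 °C; then AcOH, −78 °C
Reagents that add atoms: none
Why: conjugate hydride transfer to the unhindered exocyclic methylene gives the copper enolate and leaves the prenyl alkene, ketone and silyl ether alone; in the enolate the C2 methyl is pseudoaxial (A1,2 strain with the C3 methyl), and cold protonation from the face anti to it places H trans to the C2 methyl, so the two methyls are cis and C3 is R.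

Step 11
Reactants: 16 (2S,3R)-8-[(1R)-3-{[tert-butyl(dimethyl)silyl]oxy}-1-phenylpropyl]-7-methoxy-5-(methoxymethoxy)-2,3-dimethyl-6-(3-methylbut-2-en-1-yl)-2,3-dihydro-4H-chromen-4-one
Product: 17 (2S,3R)-8-[(1R)-3-hydroxy-1-phenylpropyl]-7-methoxy-5-(methoxymethoxy)-2,3-dimethyl-6-(3-methylbut-2-en-1-yl)-2,3-dihydro-4H-chromen-4-one
Conditions: HF·pyridine, pyridine, THF, 0 °C → rt
Reagents that add atoms: none
Why: fluoride cleavage of the primary silyl ether in a buffered, non-basic medium; the acetal survives and no enolate forms, so C3 is not at risk.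

Step 12
Reactants: 17 (2S,3R)-8-[(1R)-3-hydroxy-1-phenylpropyl]-7-methoxy-5-(methoxymethoxy)-2,3-dimethyl-6-(3-methylbut-2-en-1-yl)-2,3-dihydro-4H-chromen-4-one
Product: 18 (3R)-3-[(2S,3R)-7-methoxy-5-(methoxymethoxy)-2,3-dimethyl-6-(3-methylbut-2-en-1-yl)-4-oxo-3,4-dihydro-2H-chromen-8-yl]-3-phenylpropanoic acid
Conditions: TEMPO (0.2 equiv), PhI(OAc)2 (2.5 equiv), MeCN–H2O (1:1), rt
Reagents that add atoms: water, O
Why: oxoammonium oxidation of the primary alcohol to the aldehyde and, through its hydrate, to the acid; the medium is weakly acidic, the trisubstituted alkene and the fully substituted aryl ethers are not attacked, and O5 is still masked so no phenol is exposed to the oxidant.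

Step 13
Reactants: 18 (3R)-3-[(2S,3R)-7-methoxy-5-(methoxymethoxy)-2,3-dimethyl-6-(3-methylbut-2-en-1-yl)-4-oxo-3,4-dihydro-2H-chromen-8-yl]-3-phenylpropanoic acid
Product: 19 (3R)-3-[(2S,3R)-5-hydroxy-7-methoxy-2,3-dimethyl-6-(3-methylbut-2-en-1-yl)-4-oxo-3,4-dihydro-2H-chromen-8-yl]-3-phenylpropanoic acid
Conditions: 3 M aq. HCl–THF (1:4), rt
Reagents that add atoms: none
Why: acetal hydrolysis; the O5 acetal is peri to C4=O, so hydrolysis is assisted by the carbonyl and the released phenol is held in a hydrogen bond, which should allow dilute acid at room temperature; the medium is not alcoholic, so the carboxyl group is not esterified.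

## Compound list

1 | 5,7-dihydroxycoumarin | O=c1ccc2c(O)cc(O)cc2o1 | starting material
2 | 5-hydroxy-7-(methoxymethoxy)-2H-chromen-2-one | O=c1ccc2c(O)cc(OCOC)cc2o1 | intermediate
3 | 2-methylbut-3-en-2-ol | CC(C)(O)C=C | starting material
4 | methyl 2-methylbut-3-en-2-yl carbonate | COC(=O)OC(C)(C)C=C | intermediate
5 | 7-(methoxymethoxy)-5-[(2-methylbut-3-en-2-yl)oxy]-2H-chromen-2-one | O=c1ccc2c(OC(C)(C)C=C)cc(OCOC)cc2o1 | intermediate
6 | 5-hydroxy-7-(methoxymethoxy)-6-(3-methylbut-2-en-1-yl)-2H-chromen-2-one | O=c1ccc2c(O)c(CC=C(C)C)c(OCOC)cc2o1 | intermediate (not isolated)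
7 | 5-methoxy-7-(methoxymethoxy)-6-(3-methylbut-2-en-1-yl)-2H-chromen-2-one | O=c1ccc2c(OC)c(CC=C(C)C)c(OCOC)cc2o1 | intermediate
8 | phenylboronic acid | OB(O)c1ccccc1 | starting material
9 | (4R)-5-methoxy-7-(methoxymethoxy)-6-(3-methylbut-2-en-1-yl)-4-phenyl-3,4-dihydro-2H-chromen-2-one | COc1c(CC=C(C)C)c(OCOC)cc2c1[C@H](CC(=O)O2)c1ccccc1 | intermediate
10 | 2-[(1R)-3-hydroxy-1-phenylpropyl]-3-methoxy-5-(methoxymethoxy)-4-(3-methylbut-2-en-1-yl)phenol | COc1c(CC=C(C)C)c(OCOC)cc(O)c1[C@H](CCO)c1ccccc1 | intermediate
11 | 2-[(1R)-3-{[tert-butyl(dimethyl)silyl]oxy}-1-phenylpropyl]-3-methoxy-5-(methoxymethoxy)-4-(3-methylbut-2-en-1-yl)phenol | COc1c(CC=C(C)C)c(OCOC)cc(O)c1[C@H](CCO[Si](C)(C)C(C)(C)C)c1ccccc1 | intermediate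
12 | 2-[(1R)-3-{[tert-butyl(dimethyl)silyl]oxy}-1-phenylpropyl]-6-iodo-3-methoxy-5-(methoxymethoxy)-4-(3-methylbut-2-en-1-yl)phenol | COc1c(CC=C(C)C)c(OCOC)c(I)c(O)c1[C@H](CCO[Si](C)(C)C(C)(C)C)c1ccccc1 | intermediate
13 | carbon monoxide | [C-]#[O+] | starting material
14 | buta-1,2-diene | C=C=CC | starting material
15 | (2S)-8-[(1R)-3-{[tert-butyl(dimethyl)silyl]oxy}-1-phenylpropyl]-7-methoxy-5-(methoxymethoxy)-2-methyl-3-methylidene-6-(3-methylbut-2-en-1-yl)-2,3-dihydro-4H-chromen-4-one | COc1c(CC=C(C)C)c(OCOC)c2c(c1[C@H](CCO[Si](C)(C)C(C)(C)C)c1ccccc1)O[C@@H](C)C(=C)C2=O | intermediate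
16 | (2S,3R)-8-[(1R)-3-{[tert-butyl(dimethyl)silyl]oxy}-1-phenylpropyl]-7-methoxy-5-(methoxymethoxy)-2,3-dimethyl-6-(3-methylbut-2-en-1-yl)-2,3-dihydro-4H-chromen-4-one | COc1c(CC=C(C)C)c(OCOC)c2c(c1[C@H](CCO[Si](C)(C)C(C)(C)C)c1ccccc1)O[C@@H](C)[C@@H](C)C2=O | intermediate
17 | (2S,3R)-8-[(1R)-3-hydroxy-1-phenylpropyl]-7-methoxy-5-(methoxymethoxy)-2,3-dimethyl-6-(3-methylbut-2-en-1-yl)-2,3-dihydro-4H-chromen-4-one | COc1c(CC=C(C)C)c(OCOC)c2c(c1[C@H](CCO)c1ccccc1)O[C@@H](C)[C@@H](C)C2=O | intermediate
18 | (3R)-3-[(2S,3R)-7-methoxy-5-(methoxymethoxy)-2,3-dimethyl-6-(3-methylbut-2-en-1-yl)-4-oxo-3,4-dihydro-2H-chromen-8-yl]-3-phenylpropanoic acid | COc1c(CC=C(C)C)c(OCOC)c2c(c1[C@H](CC(=O)O)c1ccccc1)O[C@@H](C)[C@@H](C)C2=O | intermediate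
19 | (3R)-3-[(2S,3R)-5-hydroxy-7-methoxy-2,3-dimethyl-6-(3-methylbut-2-en-1-yl)-4-oxo-3,4-dihydro-2H-chromen-8-yl]-3-phenylpropanoic acid | COc1c(CC=C(C)C)c(O)c2c(c1[C@H](CC(=O)O)c1ccccc1)O[C@@H](C)[C@@H](C)C2=O | target

## Step count and least certain steps

Total: 13 steps. Longest linear sequence: 12 steps (1 → 2 → 5 → 7 → 9 → 10 → 11 → 12 → 15 → 16 → 17 → 18 → 19); step 2 is a one-step side branch.

**Step 9 (key step, proposed new method).**
- What may go wrong: loss of face discrimination in the attack on the π-allyl complex, because bisoxazoline control is known only without CO and CO may compete with the ligand for palladium. Further possibilities are allene insertion before CO insertion, intermolecular acylation of the phenol by the aroyl complex, and palladium hydride migration of the exocyclic double bond into the ring.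
- Fallback (known chemistry, from 12 to 16, so it also replaces step 10): commercial methyl (3R)-3-hydroxybutanoate is methylated by the Fráter–Seebach protocol (LDA, MeI) to methyl (2R,3R)-3-hydroxy-2-methylbutanoate F1. This is converted with MeNHOMe·HCl and i-PrMgCl into (2R,3R)-3-hydroxy-N-methoxy-N,2-dimethylbutanamide F2 and silylated (Et3SiCl, imidazole) to the triethylsilyl ether F3. Iodophenol 12 is deprotonated with MeLi and exchanged with t-BuLi (THF, −78 °C), and the aryllithium is acylated by F3 to give the (2R,3R)-2-methyl-3-(triethylsilyloxy)butanoyl ketone F4. The triethylsilyl ether is removed selectively (PPTS, MeOH, 0 °C) to give the β-hydroxy ketone F5. Mitsunobu closure (PPh3, diisopropyl azodicarboxylate, toluene, 0 °C) with inversion at the carbinol carbon should then give 16.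

**Step 5.**
- What may go wrong: slow carborhodation at C4, because the peri methoxy group and the electron-rich enoate retard insertion, so that protodeboronation of 8 outruns addition; facial selectivity may also erode.
- Fallback (from 7 to 10): oxidative Heck arylation of 7 with 8 (Pd(OAc)2, 1,10-phenanthroline, O2, DMF) should give 5-methoxy-7-(methoxymethoxy)-6-prenyl-4-phenylcoumarin F6. Copper hydride asymmetric conjugate reduction (Cu(OAc)2·H2O, (R)-DTBM-SEGPHOS, diethoxymethylsilane, t-BuOH, toluene) is expected to set the benzylic centre and over-reduce to the (4R)-lactol F7. NaBH4 in MeOH would then open the lactol to diol 10.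

**Step 10.**
- What may go wrong: protonation of the enolate from the wrong face, expulsion of the C8a phenoxide from the enolate on warming (retro-oxa-Michael, which would scramble C2), or equilibration to the trans isomer during work-up.
- Fallback (from 15 to 16, no new compound): diimide reduction (dipotassium azodicarboxylate, AcOH, MeOH–CH2Cl2, 0 °C). It delivers both hydrogens in one step to the face of the exocyclic alkene anti to the C2 methyl, involves no enolate, and leaves the trisubstituted prenyl alkene.

**Step 13.**
- What may go wrong: slow hydrolysis in aqueous THF, forcing longer acid exposure, with cyclisation of the prenyl group onto the freed 5-OH and epimerisation at C3 through the enol.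
- Fallback (from 16 to 19): both protecting groups are removed before the carboxyl group exists. HCl (1 M) in MeOH at 0 °C, where acetal exchange is faster, should give the 5-hydroxy primary alcohol F8. The chelated phenol is then spared by a two-stage oxidation: SO3·pyridine, DMSO, i-Pr2NEt at 0 °C to the aldehyde F9, then NaClO2, NaH2PO4 and 2-methylbut-2-ene in t-BuOH–H2O to 19.

**Step 3.**
- What may go wrong: attack at the unsubstituted allyl terminus, or palladium-mediated equilibration of the tertiary ether to the linear prenyl ether, whose Claisen shift would place a reverse prenyl group on C6.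
- Fallback (from 2 to 5): copper-assisted alkylation with 3-chloro-3-methylbut-1-yne (K2CO3, KI, CuI cat., acetone) to the 1,1-dimethylpropargyl ether F10, then semi-hydrogenation (H2, Pd/CaCO3 poisoned with Pb(OAc)2, quinoline, EtOAc) to 5.

## Further compounds

F1 | step 9 | methyl (2R,3R)-3-hydroxy-2-methylbutanoate | COC(=O)[C@H](C)[C@@H](C)O
F2 | step 9 | (2R,3R)-3-hydroxy-N-methoxy-N,2-dimethylbutanamide | CON(C)C(=O)[C@H](C)[C@@H](C)O
F3 | step 9 | (2R,3R)-N-methoxy-N,2-dimethyl-3-[(triethylsilyl)oxy]butanamide | CON(C)C(=O)[C@H](C)[C@@H](C)O[Si](CC)(CC)CC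
F4 | step 9 | (2R,3R)-1-{3-[(1R)-3-{[tert-butyl(dimethyl)silyl]oxy}-1-phenylpropyl]-2-hydroxy-4-methoxy-6-(methoxymethoxy)-5-(3-methylbut-2-en-1-yl)phenyl}-2-methyl-3-[(triethylsilyl)oxy]butan-1-one | COc1c(CC=C(C)C)c(OCOC)c(C(=O)[C@H](C)[C@@H](C)O[Si](CC)(CC)CC)c(O)c1[C@H](CCO[Si](C)(C)C(C)(C)C)c1ccccc1
F5 | step 9 | (2R,3R)-1-{3-[(1R)-3-{[tert-butyl(dimethyl)silyl]oxy}-1-phenylpropyl]-2-hydroxy-4-methoxy-6-(methoxymethoxy)-5-(3-methylbut-2-en-1-yl)phenyl}-3-hydroxy-2-methylbutan-1-one | COc1c(CC=C(C)C)c(OCOC)c(C(=O)[C@H](C)[C@@H](C)O)c(O)c1[C@H](CCO[Si](C)(C)C(C)(C)C)c1ccccc1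
F6 | step 5 | 5-methoxy-7-(methoxymethoxy)-6-(3-methylbut-2-en-1-yl)-4-phenyl-2H-chromen-2-one | O=c1cc(-c2ccccc2)c2c(OC)c(CC=C(C)C)c(OCOC)cc2o1
F7 | step 5 | (4R)-5-methoxy-7-(methoxymethoxy)-6-(3-methylbut-2-en-1-yl)-4-phenyl-3,4-dihydro-2H-chromen-2-ol (lactol, both anomers) | COc1c(CC=C(C)C)c(OCOC)cc2c1[C@H](CC(O)O2)c1ccccc1
F0 | step 10 | none | none
F8 | step 13 | (2S,3R)-5-hydroxy-8-[(1R)-3-hydroxy-1-phenylpropyl]-7-methoxy-2,3-dimethyl-6-(3-methylbut-2-en-1-yl)-2,3-dihydro-4H-chromen-4-one | COc1c(CC=C(C)C)c(O)c2c(c1[C@H](CCO)c1ccccc1)O[C@@H](C)[C@@H](C)C2=O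
F9 | step 13 | (3R)-3-[(2S,3R)-5-hydroxy-7-methoxy-2,3-dimethyl-6-(3-methylbut-2-en-1-yl)-4-oxo-3,4-dihydro-2H-chromen-8-yl]-3-phenylpropanal | COc1c(CC=C(C)C)c(O)c2c(c1[C@H](CC=O)c1ccccc1)O[C@@H](C)[C@@H](C)C2=O
F10 | step 3 | 7-(methoxymethoxy)-5-[(2-methylbut-3-yn-2-yl)oxy]-2H-chromen-2-one | O=c1ccc2c(OC(C)(C)C#C)cc(OCOC)cc2o1
A1 | alternative 1 | methyl (3R)-3-[4-ethoxy-2-hydroxy-6-(triisopropylsilyloxy)phenyl]-3-phenylpropanoate | CCOc1cc(O)c([C@H](CC(=O)OC)c2ccccc2)c(O[Si](C(C)C)(C(C)C)C(C)C)c1
A2 | alternative 1 | 3-ethoxycyclobut-2-en-1-one | CCOC1=CC(=O)C1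
A3 | alternative 1 | methyl (3R)-3-phenyl-5-[(triisopropylsilyl)oxy]pent-4-ynoate | CC(C)[Si](C(C)C)(C(C)C)OC#C[C@H](CC(=O)OC)c1ccccc1
A4 | alternative 2 | methyl (3R)-3-[(2S,3R)-5-acetoxy-7-methoxy-2,3-dimethyl-6-(3-methylbut-2-en-1-yl)-4-oxo-3,4-dihydro-2H-chromen-8-yl]-3-phenylpropanoate | COc1c(CC=C(C)C)c(OC(C)=O)c2c(c1[C@H](CC(=O)OC)c1ccccc1)O[C@@H](C)[C@@H](C)C2=O
A5 | alternative 2 | methyl (3R)-3-[4-acetoxy-3-(2-diazopropanoyl)-2-ethoxy-6-methoxy-5-(3-methylbut-2-en-1-yl)phenyl]-3-phenylpropanoate | COc1c(CC=C(C)C)c(OC(C)=O)c(C(=O)C(C)=[N+]=[N-])c(OCC)c1[C@H](CC(=O)OC)c1ccccc1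
A6 | alternative 3 | methyl (3R)-3-[(2S,3R)-7-methoxy-5-(methoxymethoxy)-2,3-dimethyl-6-(3-methylbut-2-en-1-yl)-4-oxo-3,4-dihydro-2H-chromen-8-yl]-3-phenylpropanoate | COc1c(CC=C(C)C)c(OCOC)c2c(c1[C@H](CC(=O)OC)c1ccccc1)O[C@@H](C)[C@@H](C)C2=O
A7 | alternative 3 | methyl (3R)-3-{2-hydroxy-3-[(2R,3R)-3-hydroxy-2-methylbutanoyl]-6-methoxy-4-(methoxymethoxy)-5-(3-methylbut-2-en-1-yl)phenyl}-3-phenylpropanoate | COc1c(CC=C(C)C)c(OCOC)c(C(=O)[C@H](C)[C@@H](C)O)c(O)c1[C@H](CC(=O)OC)c1ccccc1
A8 | alternative 3 | methyl (3R)-3-hydroxybutanoate | C[C@@H](O)CC(=O)OC
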